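**Plan**

- Retrosynthesis: the three O–benzyl bonds are cut first, then ring A is taken back to its 2,4-dioxocyclohexane level and opened at C1–C6 and C3–C4 into acetoacetate 16 and enoate 7.
- Acetoacetate 16 is cut at the ester C–O bond (acetoacetylation of alcohol 13) and at the aryl–CH2 bond of ring B (B-alkyl Suzuki–Miyaura coupling); enoate 7 is cut at C2=C3 (cross-metathesis).
- Both chains are cut at the C–C bond next to the carbinol carbon (Grignard opening of (R)-2-propyloxirane).
- Forward: each chain is made in three steps; step 7 joins them and closes ring A in the same operation; ring A is then aromatised and all benzyl groups are removed last. Ring B is bought intact.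
- Stereochemistry: both (R) carbinol centres come from (R)-2-propyloxirane, whose C–O bond is never broken; the two ring stereocentres made in step 7 are erased in step 8.
- Enabling feature: ring A is a 6-alkyl-2,4-dihydroxybenzoate, so C1 with its ester, C2–O and C3 map onto an acetoacetate ester, and C4–O, C5 and C6 with its chain map onto an alk-2-enoate.

Key step: step 7

Assumption: 1,3-bis(benzyloxy)-5-bromobenzene (11) is taken as a catalogue compound; ring carbons C1 and C6 of dione 18 are drawn without configuration because both are lost on aromatisation.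

**Route**

Step 1
Reactants: 1 8-bromooct-1-ene; 2 (R)-2-propyloxirane
Product: 4 (4R)-tridec-12-en-4-ol, via oct-7-enylmagnesium bromide 3 (not isolated)
Conditions: Mg, THF, 23→45 °C; then 2, CuI (10 mol %), THF, −30→0 °C; 1 M HCl
Reagents that add atoms: none
Why: Under CuI catalysis the primary Grignard reagent 3 opens the monosubstituted epoxide by SN2 attack at its unsubstituted carbon (copper-catalysed Grignard opening of an epoxide), so the C–O bond at the stereocentre of 2 is never broken and the carbinol of 4 is (R).

Step 2
Reactants: 4 (4R)-tridec-12-en-4-ol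
Product: 5 (10R)-10-(benzyloxy)tridec-1-ene
Conditions: NaH, BnBr, Bu4NI (cat.), THF–DMF, 0→23 °C
Reagents that add atoms: benzyl bromide, BrCc1ccccc1
Why: Williamson ether synthesis: the sodium alkoxide is benzylated on oxygen, which leaves the carbinol configuration and the terminal alkene untouched.

Step 3
Reactants: 5 (10R)-10-(benzyloxy)tridec-1-ene; 6 methyl acrylate
Product: 7 methyl (2E,11R)-11-(benzyloxy)tetradec-2-enoate
Conditions: second-generation Grubbs catalyst RuCl2(=CHPh)(PCy3)(H2IMes) (3 mol %), 6 (4 equiv), CH2Cl2, 40 °C
Reagents that add atoms: none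
Why: Olefin cross-metathesis of a terminal alkene with an excess of the electron-poor acrylate is selective for the hetero-coupled (E)-enoate and is driven by loss of ethene; the benzyl ether is inert and the alkene geometry has no bearing on step 7.

Step 4
Reactants: 8 6-bromohex-1-ene; 2 (R)-2-propyloxirane
Product: 10 (4R)-undec-10-en-4-ol, via hex-5-enylmagnesium bromide 9 (not isolated)
Conditions: Mg, THF, 23→45 °C; then 2, CuI (10 mol %), THF, −30→0 °C; 1 M HCl
Reagents that add atoms: none
Why: The same copper-catalysed Grignard opening at the unsubstituted epoxide carbon carries the (R) configuration of 2 unchanged into the carbinol that will become the ester oxygen-bearing centre.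

Step 5
Reactants: 10 (4R)-undec-10-en-4-ol; 11 1,3-bis(benzyloxy)-5-bromobenzene
Product: 13 (4R)-11-[3,5-bis(benzyloxy)phenyl]undecan-4-ol, via bis(9-BBN) borane adduct 12 (not isolated)
Conditions: 9-BBN (2.5 equiv), THF, 0→50 °C; then 11, Pd(dppf)Cl2 (5 mol %), aq. K3PO4, DMF, 60 °C
Reagents that add atoms: none
Why: 9-BBN hydroborates the terminal alkene at the primary carbon (one further equivalent is taken up by the hydroxyl as a borinate that hydrolyses in the aqueous coupling), and the primary alkylborane transfers its chain to the arylpalladium bromide formed from 11 and zerovalent palladium (B-alkyl Suzuki–Miyaura coupling), the dppf ligand favouring reductive elimination over β-hydride elimination; the benzyl ethers and the stereocentre are not involved.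

Step 6
Reactants: 13 (4R)-11-[3,5-bis(benzyloxy)phenyl]undecan-4-ol; 14 2,2,6-trimethyl-4H-1,3-dioxin-4-one
Product: 16 (8R)-1-[3,5-bis(benzyloxy)phenyl]undecan-8-yl 3-oxobutanoate, via acetylketene 15 (not isolated)
Conditions: 14 (1.5 equiv), xylene, 135 °C, acetone distilled off
Reagents that add atoms: none
Why: Thermal retro-[4+2] fragmentation of the dioxinone releases acetone and acetylketene 15, which is captured by the secondary hydroxyl (acetoacetylation under neutral conditions), so the hindered ester bond is made at oxygen with retention at the carbinol carbon.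

Step 7
Reactants: 16 (8R)-1-[3,5-bis(benzyloxy)phenyl]undecan-8-yl 3-oxobutanoate; 7 methyl (2E,11R)-11-(benzyloxy)tetradec-2-enoate
Product: 18 (8R)-1-[3,5-bis(benzyloxy)phenyl]undecan-8-yl 6-[(8R)-8-(benzyloxy)undecyl]-2,4-dioxocyclohexane-1-carboxylate, via Michael adduct 17 (not isolated)
Conditions: KOC(CH3)3 (1.1 equiv), 7 (1.2 equiv), (CH3)3COH–THF, 23→70 °C; then 1 M HCl, 0 °C
Reagents that add atoms: none
Why: tert-Butoxide deprotonates 16 at the carbon between its carbonyls and this enolate adds to the β-carbon of 7 (Michael addition, C1–C6); proton transfer then exposes the methyl ketone enolate, which attacks the methyl ester carbonyl and expels methoxide (intramolecular Claisen condensation of Dieckmann type, C3–C4), and the acidic dione is held as its potassium enolate until acidification. The closest known reaction is the alkoxide-mediated condensation of alkyl acetoacetates with crotonates and higher alk-2-enoates to alkyl 6-alkyl-2,4-dioxocyclohexane-1-carboxylates. Ring A closes in a 6-exo-trig mode, the attacked ester C=O lying outside the forming ring. The new stereocentres at C1 and C6 are not controlled (trans should prevail through equilibration at C1) and need not be, since step 8 erases both, while the two carbinol centres lie far from any enolisable site. The step needs the methyl ester to be acylated and the secondary ester to be spared, and geometry secures this: only the methyl ester carbonyl lies six atoms from the ketone methyl carbon, while the secondary ester sits on the nucleophilic carbon and is masked within the β-keto ester enolate. Competing O-acylation to an enol lactone is reversible under alkoxide and is drained by the irreversible deprotonation of the β-diketone, and the hindered tert-butoxide avoids ester exchange.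

Step 8
Reactants: 18 (8R)-1-[3,5-bis(benzyloxy)phenyl]undecan-8-yl 6-[(8R)-8-(benzyloxy)undecyl]-2,4-dioxocyclohexane-1-carboxylate
Product: 20 (8R)-1-[3,5-bis(benzyloxy)phenyl]undecan-8-yl 6-[(8R)-8-(benzyloxy)undecyl]-2,4-dihydroxybenzoate, via 3-bromo dione 19 (not isolated)
Conditions: Br2 (1.0 equiv), DMF, 0 °C; then 80 °C
Reagents that add atoms: none
Why: The enolised β-diketone should be brominated at C3 far faster than the dialkoxyarene of ring B, and on warming in DMF the bromodione loses HBr by 1,4-elimination through its C4–C5 enol and tautomerises to the resorcylate (bromination–dehydrobromination aromatisation, well precedented on simple alkyl 6-alkyl-2,4-dioxocyclohexane-1-carboxylates); any stray aryl bromide or lost benzyl group would be levelled in step 9.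

Step 9
Reactants: 20 (8R)-1-[3,5-bis(benzyloxy)phenyl]undecan-8-yl 6-[(8R)-8-(benzyloxy)undecyl]-2,4-dihydroxybenzoate
Product: 21 integracin B, (8R)-1-(3,5-dihydroxyphenyl)undecan-8-yl 2,4-dihydroxy-6-[(8R)-8-hydroxyundecyl]benzoate
Conditions: H2 (1 atm), Pd(OH)2/C, EtOAc–MeOH, 23 °C
Reagents that add atoms: none
Why: Hydrogenolysis over palladium cleaves the two aryl benzyl ethers and the secondary alkyl benzyl ether (and would also reduce any aryl C–Br bond), while the non-benzylic secondary benzoate ester, both arenes and both carbinol centres are inert.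

**Compound list**

1 | 8-bromooct-1-ene | C=CCCCCCCBr | starting material
2 | (R)-2-propyloxirane | CCC[C@@H]1CO1 | starting material
3 | oct-7-enylmagnesium bromide | C=CCCCCCC[Mg]Br | intermediate (not isolated)
4 | (4R)-tridec-12-en-4-ol | CCC[C@@H](O)CCCCCCCC=C | intermediate
5 | (10R)-10-(benzyloxy)tridec-1-ene | CCC[C@@H](OCc1ccccc1)CCCCCCCC=C | intermediate
6 | methyl acrylate (methyl prop-2-enoate) | C=CC(=O)OC | starting material
7 | methyl (2E,11R)-11-(benzyloxy)tetradec-2-enoate | CCC[C@@H](OCc1ccccc1)CCCCCCC/C=C/C(=O)OC | intermediate
8 | 6-bromohex-1-ene | C=CCCCCBr | starting material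
9 | hex-5-enylmagnesium bromide | C=CCCCC[Mg]Br | intermediate (not isolated)
10 | (4R)-undec-10-en-4-ol | CCC[C@@H](O)CCCCCC=C | intermediate
11 | 1,3-bis(benzyloxy)-5-bromobenzene | Brc1cc(OCc2ccccc2)cc(OCc2ccccc2)c1 | starting material
12 | 9-[(8R)-8-(9-borabicyclo[3.3.1]nonan-9-yloxy)undecyl]-9-borabicyclo[3.3.1]nonane | CCC[C@@H](OB1C2CCCC1CCC2)CCCCCCCB1C2CCCC1CCC2 | intermediate (not isolated)
13 | (4R)-11-[3,5-bis(benzyloxy)phenyl]undecan-4-ol | CCC[C@@H](O)CCCCCCCc1cc(OCc2ccccc2)cc(OCc2ccccc2)c1 | intermediate
14 | 2,2,6-trimethyl-4H-1,3-dioxin-4-one | CC1=CC(=O)OC(C)(C)O1 | starting material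
15 | acetylketene (3-oxobut-1-en-1-one) | CC(=O)C=C=O | intermediate (not isolated)
16 | (8R)-1-[3,5-bis(benzyloxy)phenyl]undecan-8-yl 3-oxobutanoate | CC(=O)CC(=O)O[C@H](CCC)CCCCCCCc1cc(OCc2ccccc2)cc(OCc2ccccc2)c1 | intermediate
17 | 1-{(8R)-1-[3,5-bis(benzyloxy)phenyl]undecan-8-yl} 5-methyl 2-acetyl-3-[(8R)-8-(benzyloxy)undecyl]pentanedioate (C2 and C3 unspecified) | CCC[C@@H](OCc1ccccc1)CCCCCCCC(CC(=O)OC)C(C(C)=O)C(=O)O[C@H](CCC)CCCCCCCc1cc(OCc2ccccc2)cc(OCc2ccccc2)c1 | intermediate (not isolated)
18 | (8R)-1-[3,5-bis(benzyloxy)phenyl]undecan-8-yl 6-[(8R)-8-(benzyloxy)undecyl]-2,4-dioxocyclohexane-1-carboxylate (C1 and C6 unspecified) | CCC[C@@H](OCc1ccccc1)CCCCCCCC1CC(=O)CC(=O)C1C(=O)O[C@H](CCC)CCCCCCCc1cc(OCc2ccccc2)cc(OCc2ccccc2)c1 | intermediate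
19 | (8R)-1-[3,5-bis(benzyloxy)phenyl]undecan-8-yl 6-[(8R)-8-(benzyloxy)undecyl]-3-bromo-2,4-dioxocyclohexane-1-carboxylate (ring centres unspecified) | CCC[C@@H](OCc1ccccc1)CCCCCCCC1CC(=O)C(Br)C(=O)C1C(=O)O[C@H](CCC)CCCCCCCc1cc(OCc2ccccc2)cc(OCc2ccccc2)c1 | intermediate (not isolated)
20 | (8R)-1-[3,5-bis(benzyloxy)phenyl]undecan-8-yl 6-[(8R)-8-(benzyloxy)undecyl]-2,4-dihydroxybenzoate | CCC[C@@H](OCc1ccccc1)CCCCCCCc1cc(O)cc(O)c1C(=O)O[C@H](CCC)CCCCCCCc1cc(OCc2ccccc2)cc(OCc2ccccc2)c1 | intermediate
21 | integracin B, (8R)-1-(3,5-dihydroxyphenyl)undecan-8-yl 2,4-dihydroxy-6-[(8R)-8-hydroxyundecyl]benzoate | CCC[C@@H](O)CCCCCCCc1cc(O)cc(O)c1C(=O)O[C@H](CCC)CCCCCCCc1cc(O)cc(O)c1 | target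

**Step count and risks**

Total steps: 9. Longest linear sequence: 6 steps (1, 2, 3, 7, 8, 9 or 4, 5, 6, 7, 8, 9).

Step 7. The conjugate addition of the hindered acetoacetate enolate to the β-alkyl enoate may be slow and reversible, so that deconjugation of 7 by γ-deprotonation, retro-Claisen loss of the acetyl group, or exchange of the secondary ester by liberated methoxide overtakes ring closure. The fallback redistributes donor and acceptor so that a malonate adds to an enone. Setting out from 13, acylation with methyl 3-chloro-3-oxopropanoate and pyridine in CH2Cl2 should give the mixed malonate methyl (8R)-1-[3,5-bis(benzyloxy)phenyl]undecan-8-yl propanedioate F1. Setting out from 5, cross-metathesis with but-3-en-2-one under the second-generation Grubbs catalyst should give the enone (3E,12R)-12-(benzyloxy)pentadec-3-en-2-one F2. With KOC(CH3)3 in (CH3)3COH the malonate anion of F1 should add to F2, again forming C1–C6, and the methyl ketone enolate should then close on the less hindered methyl ester, forming C2–C3 in place of C3–C4. This returns the route at dione 18.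

Step 8. Bromine may be consumed by electrophilic substitution on the dialkoxyarene of ring B before the dione is fully brominated, and the HBr accumulating at 80 °C may strip benzyl groups or leave the sequence stalled at the bromodione. The fallback replaces stoichiometric electrophilic bromine and thermal dehydrobromination by a catalytic iodine cycle with DMSO as terminal oxidant (I2, 20 mol %, DMSO, 80–100 °C), a known oxidative aromatisation of cyclohexenones and cyclic 1,3-diones. Iodine does not substitute the benzyl-protected arene without an activator, and the HI formed is reoxidised as it appears. It sets out from 18 and returns at 20; no compound outside the list is made on this path (none F0).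

Step 5. The free hydroxyl may divert borane and leave hydroboration incomplete, and protodeboronation or β-hydride elimination at palladium may return chain-reduced or alkene-isomerised material in place of the coupled product. The fallback forms the aryl–chain link by olefin metathesis and saturates it without touching the benzyl ethers. 3,5-Bis(benzyloxy)benzaldehyde is methylenated (methyltriphenylphosphonium bromide, KOC(CH3)3, THF; Wittig reaction) to 1,3-bis(benzyloxy)-5-ethenylbenzene F3. Setting out from 10, cross-metathesis with F3 under the second-generation Grubbs catalyst should give (4R,10E)-11-[3,5-bis(benzyloxy)phenyl]undec-10-en-4-ol F4. Diimide reduction of the styrenyl double bond (4-methylbenzenesulfonohydrazide, NaOAc, THF–H2O, reflux) then returns the route at 13.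

**Further compounds**

F1 | step 7 | methyl (8R)-1-[3,5-bis(benzyloxy)phenyl]undecan-8-yl propanedioate | COC(=O)CC(=O)O[C@H](CCC)CCCCCCCc1cc(OCc2ccccc2)cc(OCc2ccccc2)c1
F2 | step 7 | (3E,12R)-12-(benzyloxy)pentadec-3-en-2-one | CCC[C@@H](OCc1ccccc1)CCCCCCC/C=C/C(C)=O
F0 | step 8 | none | none
F3 | step 5 | 1,3-bis(benzyloxy)-5-ethenylbenzene | C=Cc1cc(OCc2ccccc2)cc(OCc2ccccc2)c1
F4 | step 5 | (4R,10E)-11-[3,5-bis(benzyloxy)phenyl]undec-10-en-4-ol | CCC[C@@H](O)CCCCC/C=C/c1cc(OCc2ccccc2)cc(OCc2ccccc2)c1
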